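**Plan**
- The retrosynthesis first cuts the two aryl–C7 and aryl–C7' bonds. Each benzylic carbon carries a ring oxygen of the cis-fused 3,7-dioxabicyclo[3.3.0]octane (C7'–O1 in ring A, C7–O2 in ring B), so each is a masked lactol carbon. Each aryl is a 2,6-dimethoxyphenol bound through its only free activated carbon, para to OH with both ortho carbons methoxylated.
- This leads back to bis-lactol 11 and hydroxy bis-lactone 10. The C7–C8–C8'–C7' chain of 10 is the carbon chain of (R)-malic acid (its carbinol C2 is C8). The C8–C9 and C8'–C9' bonds are then cut to two one-carbon units from benzyl chloromethyl ether.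
- Forward: the chain is extended first at malate C3 (C8'–C9', dianion alkylation), then at C2 (C8–C9, dioxolanone enolate alkylation). Hydrogenolysis closes rings B and A together as γ-lactones, reduction gives the bis-lactol, and the double arylation closes no ring.
- Stereochemistry: C8 is the malic acid stereocentre, kept through an acetal relay. C8' is set by the chelated dianion alkylation. C7 and C7' are set by convex-face attack on the bicyclic oxocarbenium ions.

Key step: step 8

Remark: lignan numbering is used from 10 onward (C7, C7' benzylic; C8 carbinol; C8' ring-fusion CH; C9 on C8 and C9' on C8' are the OCH2 carbons; ring A = O1, C7', C8', C8, C9; ring B = O2, C7, C8, C8', C9'). Compounds 11 and 13 are carried as anomeric mixtures, which is immaterial because the lactol carbons are ionised in step 8.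

**Route**

Step 1
Reactants: 1 (R)-malic acid
Product: 2 diethyl (R)-malate
Conditions: EtOH, H2SO4 (cat.), reflux
Reagents that add atoms: ethanol, CCO
Why: Fischer esterification converts both carboxyl groups into ethyl esters without touching the C2 stereocentre and gives a THF-soluble substrate for dianion chemistry.

Step 2
Reactants: 2 diethyl (R)-malate; 3 benzyl chloromethyl ether
Product: 4 diethyl (2R,3S)-3-(benzyloxymethyl)-2-hydroxybutanedioate
Conditions: LiN(i-Pr)2 (2.1 equiv), THF, −78 → −20 °C; then 3, −78 → −10 °C
Reagents that add atoms: benzyl chloromethyl ether (3), ClCOCc1ccccc1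
Why: Fráter–Seebach alkylation, in which the chelated lithium alkoxide–enolate dianion of the β-hydroxy ester is C-alkylated by the reactive α-chloro ether on the face anti to the ester group at the carbinol carbon, which should set C3 as S in the erythro (2R,3S) product, the minor diastereomer being removed by chromatography.

Step 3
Reactants: 4 diethyl (2R,3S)-3-(benzyloxymethyl)-2-hydroxybutanedioate
Product: 5 (2R,3S)-3-(benzyloxymethyl)-2-hydroxybutanedioic acid
Conditions: LiOH, THF–H2O, 0 °C → rt; then aq. HCl
Reagents that add atoms: lithium hydroxide, [Li+].[OH-]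
Why: Ester saponification at low temperature, where acyl substitution by hydroxide is far faster than deprotonation at C3, so neither epimerisation nor β-elimination of benzyloxide is expected.

Step 4
Reactants: 5 (2R,3S)-3-(benzyloxymethyl)-2-hydroxybutanedioic acid; 6 pivalaldehyde
Product: 7 (2S)-3-(benzyloxy)-2-[(2R,4R)-2-tert-butyl-5-oxo-1,3-dioxolan-4-yl]propanoic acid (cis-dioxolanone)
Conditions: t-BuCHO, TsOH·H2O (cat.), H2SO4 (cat.), pentane, reflux (Dean–Stark)
Reagents that add atoms: pivalaldehyde (6), CC(C)(C)C=O
Why: Acid-catalysed acetalisation of the α-hydroxy acid unit under water removal should favour the five-membered dioxolanone over the six-membered dioxanone and, under thermodynamic control, place tert-butyl cis to the side chain, which creates the acetal stereocentre (R) that relays the C2 configuration, the cis isomer being purified by crystallisation.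

Step 5
Reactants: 7 (2S)-3-(benzyloxy)-2-[(2R,4R)-2-tert-butyl-5-oxo-1,3-dioxolan-4-yl]propanoic acid; 3 benzyl chloromethyl ether
Product: 8 (2S)-3-(benzyloxy)-2-[(2R,4S)-4-(benzyloxymethyl)-2-tert-butyl-5-oxo-1,3-dioxolan-4-yl]propanoic acid
Conditions: LiN(SiMe3)2 (2.1 equiv), THF, −78 °C; then 3, −78 → −30 °C
Reagents that add atoms: benzyl chloromethyl ether (3), ClCOCc1ccccc1
Why: Dioxolanone enolate alkylation by the principle of self-regeneration of stereocentres, in which the carboxylate formed first shields C3–H from enolisation and the ring enolate is alkylated on the face opposite to tert-butyl, so that CH2OBn takes the place of the former C2–H with overall retention and creates the quaternary carbinol centre (future C8).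

Step 6
Reactants: 8 (2S)-3-(benzyloxy)-2-[(2R,4S)-4-(benzyloxymethyl)-2-tert-butyl-5-oxo-1,3-dioxolan-4-yl]propanoic acid
Product: 10 (1S,5S)-1-hydroxy-3,7-dioxabicyclo[3.3.0]octane-2,6-dione, via diol acid 9 (not isolated)
Conditions: H2 (1 atm), 10% Pd/C, THF, rt; filter; then TsOH·H2O (cat.), 50 °C
Reagents that add atoms: none
Why: Hydrogenolysis of both benzyl ethers is followed by acid-catalysed transacylation of the C9' hydroxyl onto the dioxolanone carbonyl (ring B, releasing pivalaldehyde and the tertiary hydroxyl) and lactonisation of the C9 hydroxyl with the free carboxyl (ring A), a double γ-lactonisation that sets no stereocentre and that only the desired diastereomer can complete because the bicycle must be cis-fused.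

Step 7
Reactants: 10 (1S,5S)-1-hydroxy-3,7-dioxabicyclo[3.3.0]octane-2,6-dione
Product: 11 (1S,5S)-3,7-dioxabicyclo[3.3.0]octane-1,2,6-triol (bis-lactol, anomeric mixture)
Conditions: i-Bu2AlH (3.3 equiv), CH2Cl2–THF, −78 °C; MeOH then Na2SO4·10H2O, filter
Reagents that add atoms: none
Why: Partial reduction of γ-lactones with i-Bu2AlH stops at the lactol stage because the tetrahedral aluminium alkoxides are stable at −78 °C (one equivalent is spent on the tertiary hydroxyl), and the non-aqueous work-up should keep the water-soluble triol in the organic filtrate.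

Step 8
Reactants: 11 (1S,5S)-3,7-dioxabicyclo[3.3.0]octane-1,2,6-triol; 12 2,6-dimethoxyphenol
Product: 14 (7R,8S,7'S,8'R)-8-hydroxysyringaresinol, via mono-aryl lactol 13 (not isolated)
Conditions: 12 (3 equiv), Sc(OTf)3 (15 mol%), MeCN, −20 °C → rt
Reagents that add atoms: 2,6-dimethoxyphenol (12), COc1cccc(OC)c1O
Why: Sc(OTf)3 ionises each lactol C–OH to a bicyclic five-membered oxocarbenium ion, which is attacked by C4 of 2,6-dimethoxyphenol and rearomatises, expected first at C7' remote from the tertiary hydroxyl (intermediate 13) and then, on warming, at the inductively deactivated C7. The closest known reaction type is the Lewis-acid Friedel–Crafts aryl C-glycosylation of phenols with furanosyl lactols or acetates, including the acid-mediated arylation of furofuran lactols by electron-rich phenols. No ring is closed, since both tetrahydrofuran rings are already present in 11. The new stereocentres C7' (S) and C7 (R) are controlled by the cis-fused bicycle fixed by C8 and C8', each aryl entering on the convex face, cis to H-8' and to the 8-hydroxyl respectively, which is the exo,exo arrangement of the target. The step needs para-C-arylation rather than O-arylation (the ortho carbons are blocked and O-aryl acetals of this hindered phenol should re-ionise and drain to the C-aryl product), exo rather than endo attack (secured by the concave shape of the bicycle and by leaving the 8-hydroxyl free so that no participating group directs a 1,2-trans entry), and two arylations without a third, for which catalytic acid, a small excess of phenol and low temperature are relied on so that the 4-hydroxybenzyl ether bonds of the product do not re-ionise.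

**Compound list**

1 | (R)-malic acid | O[C@H](CC(=O)O)C(=O)O | starting material
2 | diethyl (R)-malate | CCOC(=O)[C@H](O)CC(=O)OCC | intermediate
3 | benzyl chloromethyl ether | ClCOCc1ccccc1 | starting material
4 | diethyl (2R,3S)-3-(benzyloxymethyl)-2-hydroxybutanedioate | CCOC(=O)[C@H](O)[C@H](COCc1ccccc1)C(=O)OCC | intermediate
5 | (2R,3S)-3-(benzyloxymethyl)-2-hydroxybutanedioic acid | OC(=O)[C@H](O)[C@H](COCc1ccccc1)C(=O)O | intermediate
6 | pivalaldehyde | CC(C)(C)C=O | starting material
7 | (2S)-3-(benzyloxy)-2-[(2R,4R)-2-tert-butyl-5-oxo-1,3-dioxolan-4-yl]propanoic acid | O=C1O[C@H](C(C)(C)C)O[C@@H]1[C@H](COCc2ccccc2)C(=O)O | intermediate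
8 | (2S)-3-(benzyloxy)-2-[(2R,4S)-4-(benzyloxymethyl)-2-tert-butyl-5-oxo-1,3-dioxolan-4-yl]propanoic acid | O=C1O[C@H](C(C)(C)C)O[C@]1(COCc2ccccc2)[C@H](COCc3ccccc3)C(=O)O | intermediate
9 | (2S)-2-[(2R,4S)-2-tert-butyl-4-(hydroxymethyl)-5-oxo-1,3-dioxolan-4-yl]-3-hydroxypropanoic acid (not isolated) | O=C1O[C@H](C(C)(C)C)O[C@]1(CO)[C@H](CO)C(=O)O | intermediate
10 | (1S,5S)-1-hydroxy-3,7-dioxabicyclo[3.3.0]octane-2,6-dione | O=C1OC[C@]2(O)C(=O)OC[C@H]12 | intermediate
11 | (1S,5S)-3,7-dioxabicyclo[3.3.0]octane-1,2,6-triol (anomeric mixture) | OC1OC[C@]2(O)C(O)OC[C@H]12 | intermediate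
12 | 2,6-dimethoxyphenol | COc1cccc(OC)c1O | starting material
13 | (1S,5R,6S)-6-(4-hydroxy-3,5-dimethoxyphenyl)-3,7-dioxabicyclo[3.3.0]octane-1,2-diol (anomeric mixture, not isolated) | COc1cc([C@H]2OC[C@]3(O)C(O)OC[C@H]23)cc(OC)c1O | intermediate
14 | 8-hydroxysyringaresinol, (1S,2R,5R,6S)-2,6-bis(4-hydroxy-3,5-dimethoxyphenyl)-3,7-dioxabicyclo[3.3.0]octan-1-ol | COc1cc([C@H]2OC[C@]3(O)[C@@H](c4cc(OC)c(O)c(OC)c4)OC[C@H]23)cc(OC)c1O | target

**Step count**

Total step count: 8. Longest linear sequence: 8 steps (1 → 14).

**Steps most likely to fail**

Step 8. Facial selectivity at C7 and C7' may be incomplete, ionisation next to the 8-hydroxyl may be slow, and the 4-hydroxybenzyl ether bonds of the product may re-ionise under the acid, causing epimerisation or ring opening by a third arylation. The fallback sets out from 11 and returns at 14. Commercial 4-bromo-2,6-dimethoxyphenol is silylated (t-BuMe2SiCl, imidazole, DMF) to tert-butyl(4-bromo-2,6-dimethoxyphenoxy)dimethylsilane F1, which is converted with Mg in THF into [4-(tert-butyldimethylsilyloxy)-3,5-dimethoxyphenyl]magnesium bromide F2. An excess of this reagent adds to the open hydroxy-aldehyde forms of 11 to give (2S,3R)-1,4-bis[4-(tert-butyldimethylsilyloxy)-3,5-dimethoxyphenyl]-2,3-bis(hydroxymethyl)butane-1,2,4-triol F3, whose benzylic configuration is immaterial. Catalytic camphorsulfonic acid in CH2Cl2 then ionises the two benzylic alcohols, and the C9' and C9 hydroxyls close rings B and A by 5-exo-trig capture. This is the classical cyclodehydration route to furofuran lignans and should place each aryl trans to the neighbouring ring carbon, hence exo, giving the bis(tert-butyldimethylsilyl) ether of 8-hydroxysyringaresinol F4. Bu4NF in THF frees the phenols to give 14. No free phenol nucleophile is present during the acid step, so over-arylation cannot occur.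

Step 5. SN2 alkylation at the hindered enolate carbon may be sluggish, allowing enolate decomposition above about −30 °C or O-alkylation of the carboxylate. The fallback sets out from 7 and returns at 10. The same dianion of 7 is treated at −78 °C with monomeric formaldehyde (from cracked paraformaldehyde), so that an aldol addition replaces the alkylation. The electrophile is then the smallest available, cannot alkylate the carboxylate, and is subject to the same facial bias (anti to tert-butyl). This should give (2S)-3-(benzyloxy)-2-[(2R,4S)-2-tert-butyl-4-(hydroxymethyl)-5-oxo-1,3-dioxolan-4-yl]propanoic acid F5. Hydrogenolysis of its single benzyl ether and acid treatment under the conditions of step 6 should deliver 10 directly.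

Step 7. Reduction may run past the lactol stage at one carbonyl while the other lags, and the water-soluble triol may be lost on isolation. The fallback sets out from 10 and returns at 11. The tertiary hydroxyl is silylated (Et3SiOTf, 2,6-lutidine, CH2Cl2) to (1S,5S)-1-(triethylsilyloxy)-3,7-dioxabicyclo[3.3.0]octane-2,6-dione F6. This lipophilic bis-lactone has no alkoxide to consume hydride and is reduced with i-Bu2AlH (2.2 equiv, CH2Cl2, −78 °C) to the extractable (1S,5S)-1-(triethylsilyloxy)-3,7-dioxabicyclo[3.3.0]octane-2,6-diol F7. Desilylation with Bu4NF buffered with AcOH in THF then gives 11.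

**Further compounds**

F1 | step 8 | tert-butyl(4-bromo-2,6-dimethoxyphenoxy)dimethylsilane | COc1cc(Br)cc(OC)c1O[Si](C)(C)C(C)(C)C
F2 | step 8 | [4-(tert-butyldimethylsilyloxy)-3,5-dimethoxyphenyl]magnesium bromide | COc1cc([Mg]Br)cc(OC)c1O[Si](C)(C)C(C)(C)C
F3 | step 8 | (2S,3R)-1,4-bis[4-(tert-butyldimethylsilyloxy)-3,5-dimethoxyphenyl]-2,3-bis(hydroxymethyl)butane-1,2,4-triol | OC[C@](O)(C(O)c1cc(OC)c(O[Si](C)(C)C(C)(C)C)c(OC)c1)[C@H](CO)C(O)c1cc(OC)c(O[Si](C)(C)C(C)(C)C)c(OC)c1
F4 | step 8 | bis(tert-butyldimethylsilyl) ether of 8-hydroxysyringaresinol | COc1cc([C@H]2OC[C@]3(O)[C@@H](c4cc(OC)c(O[Si](C)(C)C(C)(C)C)c(OC)c4)OC[C@H]23)cc(OC)c1O[Si](C)(C)C(C)(C)C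
F5 | step 5 | (2S)-3-(benzyloxy)-2-[(2R,4S)-2-tert-butyl-4-(hydroxymethyl)-5-oxo-1,3-dioxolan-4-yl]propanoic acid | O=C1O[C@H](C(C)(C)C)O[C@]1(CO)[C@H](COCc2ccccc2)C(=O)O
F6 | step 7 | (1S,5S)-1-(triethylsilyloxy)-3,7-dioxabicyclo[3.3.0]octane-2,6-dione | O=C1OC[C@]2(O[Si](CC)(CC)CC)C(=O)OC[C@H]12
F7 | step 7 | (1S,5S)-1-(triethylsilyloxy)-3,7-dioxabicyclo[3.3.0]octane-2,6-diol | OC1OC[C@]2(O[Si](CC)(CC)CC)C(O)OC[C@H]12
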